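Right now you have two earlier runs and a choice to make: how much initiator goes into the next closed flask, if you want as much monomer in chains as you can get after 1.0 h?

| setting | autumn | dawn | blue | teal | ochre | amber | grey |
|---|---|---|---|---|---|---|---|
| free monomer | 1.7 M | 1.7 M | 1.7 M | 1.7 M | 1.7 M | 1.7 M | 1.7 M |
| transfer agent | 0.017 M | 0.017 M | 0.0170 M | 0.0170 M | 0.0170 M | 0.0170 M | 0.0170 M |
| initiator | 15 mM | 340 mM | 25 mM | 50 mM | 100 mM | 200 mM | 400 mM |
| remark | run made earlier | run made earlier |  |  |  |  |  |
| time |  |  | 1.0 h | 1.0 h | 1.0 h | 1.0 h | 1.0 h |

| run | time / min | monomer in chains / % |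
|---|---|---|
| autumn | 5.00 | 2 |
| autumn | 8.00 | 1 |
| autumn | 12.0 | 1 |
| autumn | 15.0 | 0 |
| autumn | 25.0 | 0 |
| autumn | 40.0 | 3 |
| autumn | 60.0 | 3 |
| dawn | 5.00 | 50 |
| dawn | 8.00 | 66 |
| dawn | 12.0 | 74 |
| dawn | 15.0 | 79 |
| dawn | 25.0 | 85 |
| dawn | 40.0 | 81 |
| dawn | 60.0 | 84 |

(each reading ± 1.5 percentage points)

- the numbers in the tables scatter by 1.5 percentage points (one standard deviation)
- "hardly changes" means that all values lie within two and a half points (for a concentration: within two and a half percent of the largest)

- [monomer in chains] at the end for blue, teal, ochre, amber, grey, in this order
- how the row runs (hardly changes / rises all the way / falls, then rises / falls all the way / rises, then falls)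

Start with dawn. From 25.0 min on, its last 3 readings stand level, on average at 83.3% of the free monomer charged, so 0.283 M is missing from the chains. Now count turnovers: divide that gap by the initiator charged and you get w, the monomer lost to the chains per initiator charged, here 0.833. My own reading is that each initiator costs this much monomer, so the level is a ceiling C = M − wI, with M the free monomer and I the initiator charged. That gives 1.53 M for amber and 1.37 M for grey, so grey's ceiling lies lower.

Speed matters too. Autumn, with initiator 15 mM below the transfer agent's 0.017 M, ends at 3%, so I count the excess of initiator over agent and assume that the time to the level goes inversely with it. Dawn's 25.0 min then becomes 44.1 min for amber, inside the hour, but 97.3 min for ochre, beyond it. So I would charge amber's 200 mM and leave grey's 400 mM out, expecting the row to rise to amber and fall to grey. I put no numbers on the three lower flasks.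

The forecast gives 0.35 M, 0.97 M, 1.34 M, 1.41 M and 1.41 M, so rises all the way, and there it differs from my reckoning, on its own ground: “I assume this ceiling doesn't depend on initiator”.

The flasks give 0.0615 M, 0.140 M, 0.507 M, 1.52 M and 1.36 M: rises, then falls, turning at 200 mM.

    free monomer + initiator → living end + monomer in chains (k = 0.00481 M⁻¹ s⁻¹)
    free monomer + initiator → spent initiator (k = 0.0250 M⁻¹ s⁻¹)
    free monomer + living end → monomer in chains + living end, rate k3*[living end]*[free monomer] (k = 0.0829 M⁻¹ s⁻¹)
    living end + transfer agent → dead chain (kL = 0.644 M⁻¹ s⁻¹)

Grey stands below amber in part because free monomer and initiator also turn into spent initiator: the grey run without that step gives 1.70 M instead of 1.36 M, and the shape of the row changes. The same step, together with the turning of living end and transfer agent into dead chain, is part of why blue stands low: blue gives 1.55 M without the first and 1.17 M without the second, instead of 0.0615 M. The w read on dawn puts grey's ceiling at 1.37 M, and grey stands at 1.36 M with free monomer at 0%. On amber, the second flask, the same w gives 1.53 M, and after 1.00 h, with 0.863% of the free monomer still uncombined, amber holds 1.52 M.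

The runs are calculated with constants of no real substance.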